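Assumption: the target is numbered as (1R,2S,4S,5S,7R,8R)-3,3,7,11-tetramethyl-tricyclo[5.4.0.0(2,8)]undec-10-en-9-one with the (Z)-2-methylbut-2-enoate (angelate) on C4 and the isobutyrate on C5; this C1–C11 numbering is used for all tricyclic compounds.

**Retrosynthetic overview**
1. Target ⇐ tricyclic C4 alcohol (silyl ethers at C5 and C9, 11-methylidene): angelate at C4, isobutyrate at C5, then C9 oxidation and alkene migration into conjugation.
2. Seven-membered ring ⇐ C2–C3 bond and C2–H from a new Cp2TiCl epoxide-opening / sulfonylhydrazone radical cyclisation with loss of N2; the epoxide supplies the C4 oxygen.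
3. Cyclobutane and six-membered ring in one step (C1, C7, C8) ⇐ intramolecular vinylketene–alkene [2+2] of a 5,9-dioxygenated farnesoic acid, steered by the silyloxy centre that becomes C9.
4. Farnesoic acid ⇐ asymmetric vinylogous Mukaiyama aldol of a 5-oxygenated geranial with a senecioate dienolate; geranial ⇐ carboalumination of an alkyne from asymmetric propargylation of prenal (sets C5).
5. Ring order: four- and six-membered rings together, then the seven-membered ring; the enone is unveiled last.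

**Route**

Step 1
Reactants: 1 3-methylbut-2-enal; 2 allenylboronic acid pinacol ester
Product: 3 (4S)-6-methylhept-5-en-1-yn-4-ol
Conditions: (S)-TRIP [(S)-3,3'-bis(2,4,6-triisopropylphenyl)-1,1'-binaphthyl-2,2'-diyl hydrogen phosphate] (5 mol%), 4 Å molecular sieves, toluene, 0 °C; aq. NaHCO3
Reagents that add atoms: none
Why: Chiral phosphoric acid-catalysed propargylboration (allenylboronate addition through a closed six-membered transition state) of the enal, in which the catalyst antipode fixes the 4S carbinol that becomes target C5.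

Step 2
Reactants: 3 (4S)-6-methylhept-5-en-1-yn-4-ol
Product: 4 PMB ether 1-methoxy-4-({[(4S)-6-methylhept-5-en-1-yn-4-yl]oxy}methyl)benzene
Conditions: NaH, 4-methoxybenzyl chloride, THF/DMF, 0 °C→rt
Reagents that add atoms: 4-methoxybenzyl chloride (COc1ccc(CCl)cc1)
Why: Williamson etherification of the sodium alkoxide leaves the stereocentre untouched and gives an ether that survives the organoaluminium, Lewis acid and ketene steps.

Step 3
Reactants: 4 PMB ether of 3
Product: 7 (2E,5S)-5-[(4-methoxybenzyl)oxy]-3,7-dimethylocta-2,6-dien-1-ol, via alkenyldimethylalane 5 (not isolated), via lithium alkenylaluminate 6 (not isolated)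
Conditions: AlMe3, Cp2ZrCl2 (25 mol%), CH2Cl2, 0 °C→rt; then n-BuLi, THF, −78 °C; (CH2O)n, −78 °C→rt; aq. potassium sodium tartrate
Reagents that add atoms: trimethylaluminium (C[Al](C)C); paraformaldehyde as formaldehyde (C=O)
Why: Negishi zirconium-catalysed syn-carboalumination puts methyl on the internal and aluminium on the terminal alkyne carbon, and hydroxymethylation of the ate complex with retention gives the E (geraniol-type) trisubstituted alkene.

Step 4
Reactants: 7 (2E,5S)-5-[(4-methoxybenzyl)oxy]-3,7-dimethylocta-2,6-dien-1-ol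
Product: 8 (2E,5S)-5-[(4-methoxybenzyl)oxy]-3,7-dimethylocta-2,6-dienal
Conditions: MnO2, CH2Cl2, rt
Reagents that add atoms: none
Why: Chemoselective allylic alcohol oxidation with MnO2 gives the E enal without touching the PMB ether or the other alkene.

Step 5
Reactants: 9 methyl 3-methylbut-2-enoate
Product: 10 tert-butyl[(1-methoxy-3-methylbuta-1,3-dien-1-yl)oxy]dimethylsilane
Conditions: LiN(iPr)2, DMPU, THF, −78 °C; tert-butyldimethylsilyl chloride
Reagents that add atoms: tert-butyldimethylsilyl chloride (CC(C)(C)[Si](C)(C)Cl)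
Why: γ-Deprotonation of the senecioate and O-silylation of the dienolate give the silyl dienol ether (silyl ketene acetal formation).

Step 6
Reactants: 8 (2E,5S)-5-[(4-methoxybenzyl)oxy]-3,7-dimethylocta-2,6-dienal; 10 silyl dienolate
Product: 11 methyl (2E,5S,6E,9S)-5-hydroxy-9-[(4-methoxybenzyl)oxy]-3,7,11-trimethyldodeca-2,6,10-trienoate
Conditions: SiCl4, (S,S)-bisphosphoramide [pentane-1,5-diyl-linked bis(N,N'-dimethyl-1,1'-binaphthyl-2,2'-diamine phosphoramide)] (5 mol%), iPr2NEt (10 mol%), CH2Cl2, −78 °C; aq. NaHCO3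
Reagents that add atoms: none
Why: Lewis base-activated SiCl4 vinylogous Mukaiyama aldol with exclusive γ-attack on the Si face of the enal, under catalyst control, sets the 5S carbinol (future C9) that later steers the cycloaddition.

Step 7
Reactants: 11 hydroxy ester
Product: 12 methyl (2E,5S,6E,9S)-5-[(tert-butyldimethylsilyl)oxy]-9-[(4-methoxybenzyl)oxy]-3,7,11-trimethyldodeca-2,6,10-trienoate
Conditions: tert-butyldimethylsilyl chloride, imidazole, DMF, rt
Reagents that add atoms: tert-butyldimethylsilyl chloride (CC(C)(C)[Si](C)(C)Cl)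
Why: Silylation of the secondary allylic alcohol installs the bulky OTBS group that is the A(1,3) control element in step 9.

Step 8
Reactants: 12 silyl ether ester
Product: 13 (2E,5S,6E,9S)-5-[(tert-butyldimethylsilyl)oxy]-9-[(4-methoxybenzyl)oxy]-3,7,11-trimethyldodeca-2,6,10-trienoic acid
Conditions: LiOH, THF/MeOH/H2O, 45 °C; then dilute aq. HCl to pH 4, 0 °C
Reagents that add atoms: lithium hydroxide ([Li+].[OH-])
Why: Saponification of the conjugated methyl ester proceeds while the silyl and PMB ethers are stable to hydroxide.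

Step 9
Reactants: 13 trienoic acid
Product: 16 (1R,4S,5R,7R)-4-[(tert-butyldimethylsilyl)oxy]-7-{(2S)-2-[(4-methoxybenzyl)oxy]-4-methylpent-3-en-1-yl}-7-methyl-2-methylidenebicyclo[3.1.1]heptan-6-one, via acid chloride 14 (not isolated), via vinylketene 15 (not isolated)
Conditions: 1-chloro-N,N,2-trimethylprop-1-en-1-amine, CH2Cl2, 0 °C; then Et3N, toluene, 110 °C, 10 mM (slow addition)
Reagents that add atoms: none
Why: Neutral acid chloride formation, dehydrochlorination at the γ-methyl syn to the carbonyl and intramolecular vinylketene–alkene [2+2] of the bergamotene type (carbonyl carbon to the less substituted alkene carbon, hence bicyclo[3.1.1]) set target C1, C7 and C8: the E alkene puts the 7-methyl syn to the three-carbon bridge and the side chain toward the ketone, and A(1,3) strain (carbinol H eclipsing the cis methyl, OTBS outside) selects the alkene face.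

Step 10
Reactants: 16 bicyclic ketone PMB ether
Product: 17 (1R,4S,5R,7R)-4-[(tert-butyldimethylsilyl)oxy]-7-[(2S)-2-hydroxy-4-methylpent-3-en-1-yl]-7-methyl-2-methylidenebicyclo[3.1.1]heptan-6-one
Conditions: DDQ, CH2Cl2/pH 7 buffer, 0 °C
Reagents that add atoms: none
Why: Oxidative PMB ether cleavage by DDQ frees the allylic alcohol needed to direct the epoxidation.

Step 11
Reactants: 17 allylic alcohol
Product: 18 (1R,4S,5R,7R)-4-[(tert-butyldimethylsilyl)oxy]-7-{(2S)-2-[(2R)-3,3-dimethyloxiran-2-yl]-2-hydroxyethyl}-7-methyl-2-methylidenebicyclo[3.1.1]heptan-6-one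
Conditions: dimethyldioxirane (1.05 equiv), CH2Cl2/acetone, −20 °C
Reagents that add atoms: dimethyldioxirane (CC1(C)OO1)
Why: Hydroxyl-directed (hydrogen-bonded) dioxirane epoxidation of the trisubstituted alkene in its A(1,3)-minimised conformer gives the threo epoxy alcohol and so sets target C4, while the dioxirane causes no Baeyer–Villiger oxidation of the cyclobutanone and prefers the trisubstituted over the 1,1-disubstituted alkene.

Step 12
Reactants: 18 epoxy alcohol
Product: 19 (1R,4S,5R,7R)-4-[(tert-butyldimethylsilyl)oxy]-7-{(2S)-2-[(2R)-3,3-dimethyloxiran-2-yl]-2-[(triethylsilyl)oxy]ethyl}-7-methyl-2-methylidenebicyclo[3.1.1]heptan-6-one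
Conditions: chlorotriethylsilane, imidazole, CH2Cl2, 0 °C
Reagents that add atoms: chlorotriethylsilane (CC[Si](Cl)(CC)CC)
Why: Silylation of the secondary alcohol gives a TES ether that can later be removed in the presence of the TBS ether.

Step 13
Reactants: 19 TES-protected epoxy ketone
Product: 20 N'-[(1R,4S,5S,7R)-4-[(tert-butyldimethylsilyl)oxy]-7-{(2S)-2-[(2R)-3,3-dimethyloxiran-2-yl]-2-[(triethylsilyl)oxy]ethyl}-7-methyl-2-methylidenebicyclo[3.1.1]heptan-6-ylidene]-4-methylbenzenesulfonohydrazide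
Conditions: TsNHNH2, 4 Å molecular sieves, THF, rt
Reagents that add atoms: 4-methylbenzenesulfonohydrazide (Cc1ccc(cc1)S(=O)(=O)NN)
Why: Hydrazone formation on the strained, non-enolisable cyclobutanone installs a radical acceptor whose C=N geometry is irrelevant to the next step.

Step 14
Reactants: 20 tosylhydrazone
Product: 22 (1R,2S,4S,5S,7R,8R,9S)-9-[(tert-butyldimethylsilyl)oxy]-3,3,7-trimethyl-11-methylidene-5-[(triethylsilyl)oxy]tricyclo[5.4.0.0(2,8)]undecan-4-ol, via cyclised tosylhydrazide 21 (not isolated)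
Conditions: Cp2TiCl2 (30 mol%), Mn, 2,4,6-collidine·HCl, THF, rt (slow addition of 20); then Et3N, MeOH, 65 °C
Reagents that add atoms: none
Why: Proposed new method: Cp2TiCl (trivalent titanium, regenerated by Mn and collidinium chloride) opens the trisubstituted epoxide homolytically to the tertiary C3 radical with the C4–O bond retained, the radical adds 7-exo to the hydrazone carbon from the only open face (the chain sits on the C7 position that points at C2), the nitrogen radical is reduced by a second trivalent titanium and protonated, and base then expels sulfinate and N2 so that hydrogen takes the remaining position and C2 is set by ring constraint, a C=N acceptor being chosen because addition to the C=O would pass through a cyclobutyloxy radical prone to ring opening; the closest known reaction types are the Nugent–RajanBabu/Gansäuer epoxide radical cyclisations onto alkenes and carbonyls and the reductive alkylation of alkyl radicals with sulfonylhydrazones.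

Step 15
Reactants: 22 tricyclic C4 alcohol
Product: 23 (1R,2S,4S,5S,7R,8R,9S)-9-[(tert-butyldimethylsilyl)oxy]-3,3,7-trimethyl-11-methylidene-5-[(triethylsilyl)oxy]tricyclo[5.4.0.0(2,8)]undec-4-yl (2Z)-2-methylbut-2-enoate
Conditions: angelic acid, 2,4,6-trichlorobenzoyl chloride, Et3N, toluene, rt; then 22, 80 °C
Reagents that add atoms: angelic acid, (2Z)-2-methylbut-2-enoic acid (C/C=C(/C)C(O)=O)
Why: Yamaguchi esterification through the mixed 2,4,6-trichlorobenzoic anhydride, run without a nucleophilic catalyst, acylates the hindered C4 alcohol with retention of the Z geometry.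

Step 16
Reactants: 23 angelate
Product: 24 (1R,2S,4S,5S,7R,8R,9S)-9-[(tert-butyldimethylsilyl)oxy]-5-hydroxy-3,3,7-trimethyl-11-methylidenetricyclo[5.4.0.0(2,8)]undec-4-yl (2Z)-2-methylbut-2-enoate
Conditions: pyridinium 4-methylbenzenesulfonate (10 mol%), MeOH/CH2Cl2, 0 °C
Reagents that add atoms: none
Why: Mild acid-catalysed methanolysis (selective desilylation) removes the more labile TES ether and leaves the secondary TBS ether and the angelate.

Step 17
Reactants: 24 C5 alcohol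
Product: 25 (1R,2S,4S,5S,7R,8R,9S)-9-[(tert-butyldimethylsilyl)oxy]-3,3,7-trimethyl-11-methylidene-5-[(2-methylpropanoyl)oxy]tricyclo[5.4.0.0(2,8)]undec-4-yl (2Z)-2-methylbut-2-enoate
Conditions: 2-methylpropanoyl chloride, pyridine, 4-(dimethylamino)pyridine (cat.), CH2Cl2, 0 °C
Reagents that add atoms: 2-methylpropanoyl chloride (CC(C)C(Cl)=O)
Why: Acylation of the unhindered C5 alcohol under nucleophilic catalysis at low temperature avoids acyl migration.

Step 18
Reactants: 25 diester TBS ether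
Product: 26 (1R,2S,4S,5S,7R,8R,9S)-9-hydroxy-3,3,7-trimethyl-11-methylidene-5-[(2-methylpropanoyl)oxy]tricyclo[5.4.0.0(2,8)]undec-4-yl (2Z)-2-methylbut-2-enoate
Conditions: HF·pyridine, pyridine, THF, 0 °C→rt
Reagents that add atoms: none
Why: Fluoride-mediated desilylation under buffered conditions frees the C9 alcohol without touching either ester.

Step 19
Reactants: 26 C9 alcohol
Product: 28 (1R,2S,4S,5S,7R,8R)-3,3,7,11-tetramethyl-5-[(2-methylpropanoyl)oxy]-9-oxotricyclo[5.4.0.0(2,8)]undec-10-en-4-yl (2Z)-2-methylbut-2-enoate, via β,γ-unsaturated ketone 27 (not isolated)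
Conditions: Dess–Martin periodinane, NaHCO3, CH2Cl2, 0 °C→rt; then DBU (20 mol%), rt
Reagents that add atoms: none
Why: Dess–Martin oxidation gives the β,γ-unsaturated ketone and base-catalysed isomerisation (dienolate protonation at the exocyclic carbon) moves the alkene into conjugation to give the enone, while C8 is a bridgehead and cannot epimerise.

**Compound list**
1 | 3-methylbut-2-enal | CC(C)=CC=O | starting material
2 | 4,4,5,5-tetramethyl-2-(propa-1,2-dien-1-yl)-1,3,2-dioxaborolane | C=C=CB1OC(C)(C)C(C)(C)O1 | starting material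
3 | (4S)-6-methylhept-5-en-1-yn-4-ol | C#CC[C@H](O)C=C(C)C | intermediate
4 | 1-methoxy-4-({[(4S)-6-methylhept-5-en-1-yn-4-yl]oxy}methyl)benzene | C#CC[C@H](OCc1ccc(OC)cc1)C=C(C)C | intermediate
5 | {(1E,4S)-4-[(4-methoxybenzyl)oxy]-2,6-dimethylhepta-1,5-dien-1-yl}dimethylalane | C[Al](C)/C=C(\C)C[C@H](OCc1ccc(OC)cc1)C=C(C)C | intermediate
6 | lithium butyl{(1E,4S)-4-[(4-methoxybenzyl)oxy]-2,6-dimethylhepta-1,5-dien-1-yl}dimethylaluminate | [Li+].CCCC[Al-](C)(C)/C=C(\C)C[C@H](OCc1ccc(OC)cc1)C=C(C)C | intermediate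
7 | (2E,5S)-5-[(4-methoxybenzyl)oxy]-3,7-dimethylocta-2,6-dien-1-ol | OC/C=C(\C)C[C@H](OCc1ccc(OC)cc1)C=C(C)C | intermediate
8 | (2E,5S)-5-[(4-methoxybenzyl)oxy]-3,7-dimethylocta-2,6-dienal | O=C/C=C(\C)C[C@H](OCc1ccc(OC)cc1)C=C(C)C | intermediate
9 | methyl 3-methylbut-2-enoate | COC(=O)C=C(C)C | starting material
10 | tert-butyl[(1-methoxy-3-methylbuta-1,3-dien-1-yl)oxy]dimethylsilane (ketene acetal geometry not defined) | COC(O[Si](C)(C)C(C)(C)C)=CC(C)=C | intermediate
11 | methyl (2E,5S,6E,9S)-5-hydroxy-9-[(4-methoxybenzyl)oxy]-3,7,11-trimethyldodeca-2,6,10-trienoate | COC(=O)/C=C(\C)C[C@H](O)/C=C(\C)C[C@H](OCc1ccc(OC)cc1)C=C(C)C | intermediate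
12 | methyl (2E,5S,6E,9S)-5-[(tert-butyldimethylsilyl)oxy]-9-[(4-methoxybenzyl)oxy]-3,7,11-trimethyldodeca-2,6,10-trienoate | COC(=O)/C=C(\C)C[C@H](O[Si](C)(C)C(C)(C)C)/C=C(\C)C[C@H](OCc1ccc(OC)cc1)C=C(C)C | intermediate
13 | (2E,5S,6E,9S)-5-[(tert-butyldimethylsilyl)oxy]-9-[(4-methoxybenzyl)oxy]-3,7,11-trimethyldodeca-2,6,10-trienoic acid | OC(=O)/C=C(\C)C[C@H](O[Si](C)(C)C(C)(C)C)/C=C(\C)C[C@H](OCc1ccc(OC)cc1)C=C(C)C | intermediate
14 | (2E,5S,6E,9S)-5-[(tert-butyldimethylsilyl)oxy]-9-[(4-methoxybenzyl)oxy]-3,7,11-trimethyldodeca-2,6,10-trienoyl chloride | ClC(=O)/C=C(\C)C[C@H](O[Si](C)(C)C(C)(C)C)/C=C(\C)C[C@H](OCc1ccc(OC)cc1)C=C(C)C | intermediate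
15 | (5S,6E,9S)-5-[(tert-butyldimethylsilyl)oxy]-9-[(4-methoxybenzyl)oxy]-7,11-dimethyl-3-methylidenedodeca-1,6,10-trien-1-one (vinylketene) | O=C=CC(=C)C[C@H](O[Si](C)(C)C(C)(C)C)/C=C(\C)C[C@H](OCc1ccc(OC)cc1)C=C(C)C | intermediate
16 | (1R,4S,5R,7R)-4-[(tert-butyldimethylsilyl)oxy]-7-{(2S)-2-[(4-methoxybenzyl)oxy]-4-methylpent-3-en-1-yl}-7-methyl-2-methylidenebicyclo[3.1.1]heptan-6-one (7-methyl syn to the C2–C4 bridge) | CC(C)=C[C@@H](OCc1ccc(OC)cc1)C[C@@]2(C)[C@@H]3[C@@H](O[Si](C)(C)C(C)(C)C)CC(=C)[C@H]2C3=O | intermediate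
17 | (1R,4S,5R,7R)-4-[(tert-butyldimethylsilyl)oxy]-7-[(2S)-2-hydroxy-4-methylpent-3-en-1-yl]-7-methyl-2-methylidenebicyclo[3.1.1]heptan-6-one | CC(C)=C[C@@H](O)C[C@@]2(C)[C@@H]3[C@@H](O[Si](C)(C)C(C)(C)C)CC(=C)[C@H]2C3=O | intermediate
18 | (1R,4S,5R,7R)-4-[(tert-butyldimethylsilyl)oxy]-7-{(2S)-2-[(2R)-3,3-dimethyloxiran-2-yl]-2-hydroxyethyl}-7-methyl-2-methylidenebicyclo[3.1.1]heptan-6-one | CC1(C)O[C@@H]1[C@@H](O)C[C@@]2(C)[C@@H]3[C@@H](O[Si](C)(C)C(C)(C)C)CC(=C)[C@H]2C3=O | intermediate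
19 | (1R,4S,5R,7R)-4-[(tert-butyldimethylsilyl)oxy]-7-{(2S)-2-[(2R)-3,3-dimethyloxiran-2-yl]-2-[(triethylsilyl)oxy]ethyl}-7-methyl-2-methylidenebicyclo[3.1.1]heptan-6-one | CC1(C)O[C@@H]1[C@@H](O[Si](CC)(CC)CC)C[C@@]2(C)[C@@H]3[C@@H](O[Si](C)(C)C(C)(C)C)CC(=C)[C@H]2C3=O | intermediate
20 | N'-[(1R,4S,5S,7R)-4-[(tert-butyldimethylsilyl)oxy]-7-{(2S)-2-[(2R)-3,3-dimethyloxiran-2-yl]-2-[(triethylsilyl)oxy]ethyl}-7-methyl-2-methylidenebicyclo[3.1.1]heptan-6-ylidene]-4-methylbenzenesulfonohydrazide (C=N geometry not defined) | CC1(C)O[C@@H]1[C@@H](O[Si](CC)(CC)CC)C[C@@]2(C)[C@@H]3[C@@H](O[Si](C)(C)C(C)(C)C)CC(=C)[C@H]2C3=NNS(=O)(=O)c4ccc(C)cc4 | intermediate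
21 | cyclised tosylhydrazide: compound 22 in which the C2 hydrogen is replaced by NH–NH–SO2(4-methylphenyl), all other centres as in 22 | O[C@@H]1[C@@H](O[Si](CC)(CC)CC)C[C@@]2(C)[C@@H]3[C@@H](O[Si](C)(C)C(C)(C)C)CC(=C)[C@H]2[C@]3(NNS(=O)(=O)c4ccc(C)cc4)C1(C)C | intermediate
22 | (1R,2S,4S,5S,7R,8R,9S)-9-[(tert-butyldimethylsilyl)oxy]-3,3,7-trimethyl-11-methylidene-5-[(triethylsilyl)oxy]tricyclo[5.4.0.0(2,8)]undecan-4-ol | O[C@@H]1[C@@H](O[Si](CC)(CC)CC)C[C@@]2(C)[C@@H]3[C@@H](O[Si](C)(C)C(C)(C)C)CC(=C)[C@H]2[C@@H]3C1(C)C | intermediate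
23 | (1R,2S,4S,5S,7R,8R,9S)-9-[(tert-butyldimethylsilyl)oxy]-3,3,7-trimethyl-11-methylidene-5-[(triethylsilyl)oxy]tricyclo[5.4.0.0(2,8)]undec-4-yl (2Z)-2-methylbut-2-enoate | C/C=C(/C)C(=O)O[C@@H]1[C@@H](O[Si](CC)(CC)CC)C[C@@]2(C)[C@@H]3[C@@H](O[Si](C)(C)C(C)(C)C)CC(=C)[C@H]2[C@@H]3C1(C)C | intermediate
24 | (1R,2S,4S,5S,7R,8R,9S)-9-[(tert-butyldimethylsilyl)oxy]-5-hydroxy-3,3,7-trimethyl-11-methylidenetricyclo[5.4.0.0(2,8)]undec-4-yl (2Z)-2-methylbut-2-enoate | C/C=C(/C)C(=O)O[C@@H]1[C@@H](O)C[C@@]2(C)[C@@H]3[C@@H](O[Si](C)(C)C(C)(C)C)CC(=C)[C@H]2[C@@H]3C1(C)C | intermediate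
25 | (1R,2S,4S,5S,7R,8R,9S)-9-[(tert-butyldimethylsilyl)oxy]-3,3,7-trimethyl-11-methylidene-5-[(2-methylpropanoyl)oxy]tricyclo[5.4.0.0(2,8)]undec-4-yl (2Z)-2-methylbut-2-enoate | C/C=C(/C)C(=O)O[C@@H]1[C@@H](OC(=O)C(C)C)C[C@@]2(C)[C@@H]3[C@@H](O[Si](C)(C)C(C)(C)C)CC(=C)[C@H]2[C@@H]3C1(C)C | intermediate
26 | (1R,2S,4S,5S,7R,8R,9S)-9-hydroxy-3,3,7-trimethyl-11-methylidene-5-[(2-methylpropanoyl)oxy]tricyclo[5.4.0.0(2,8)]undec-4-yl (2Z)-2-methylbut-2-enoate | C/C=C(/C)C(=O)O[C@@H]1[C@@H](OC(=O)C(C)C)C[C@@]2(C)[C@@H]3[C@@H](O)CC(=C)[C@H]2[C@@H]3C1(C)C | intermediate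
27 | (1R,2S,4S,5S,7R,8R)-3,3,7-trimethyl-11-methylidene-5-[(2-methylpropanoyl)oxy]-9-oxotricyclo[5.4.0.0(2,8)]undec-4-yl (2Z)-2-methylbut-2-enoate | C/C=C(/C)C(=O)O[C@@H]1[C@@H](OC(=O)C(C)C)C[C@@]2(C)[C@@H]3C(=O)CC(=C)[C@H]2[C@@H]3C1(C)C | intermediate
28 | (1R,2S,4S,5S,7R,8R)-3,3,7,11-tetramethyl-5-[(2-methylpropanoyl)oxy]-9-oxotricyclo[5.4.0.0(2,8)]undec-10-en-4-yl (2Z)-2-methylbut-2-enoate | C/C=C(/C)C(=O)O[C@@H]1[C@@H](OC(=O)C(C)C)C[C@@]2(C)[C@@H]3C(=O)C=C(C)[C@H]2[C@@H]3C1(C)C | target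

**Step count and risks**
Total steps: 19. Longest linear sequence: 18 (steps 1–4 and 6–19; step 5 is a one-step branch).

The three steps most likely to fail:

Step 14 (the proposed new step). The β-titanoxy tertiary radical may be reduced or lose hydrogen to the isopropenyl carbinol before it cyclises, and loss of sulfinate from the hindered hydrazide may be slow. The fallback uses known chemistry, sets out from 19 and comes back at 22. Stoichiometric Cp2TiCl (Cp2TiCl2, Zn, THF) opens the epoxide of 19 and the tertiary radical adds to the titanium-bound cyclobutanone carbonyl (known epoxide–carbonyl radical cyclisation) to give the tertiary cyclobutanol F1. Ac2O/pyridine acetylates only the secondary C4 hydroxyl to give the hydroxy acetate F2. Methyl chlorooxalate with 4-(dimethylamino)pyridine gives the tertiary methyl oxalate F3. Bu3SnH with azobisisobutyronitrile in toluene at 110 °C (Barton-type deoxygenation of a tertiary oxalate) gives the deoxygenated acetate F4, and K2CO3 in MeOH removes the acetate to return 22.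

Step 9. The ketene may oligomerise, deprotonation may give the endocyclic-alkene isomer, and face selectivity from the OTBS centre may be modest (the minor diastereomer has the enantiomeric core and must be removed). The fallback sets out from 13 and comes back at 16. The acid is converted (1-chloro-N,N,2-trimethylprop-1-en-1-amine, then Me2NH) into the N,N-dimethylamide F5. Tf2O and 2,4,6-collidine in ClCH2CH2Cl (0→80 °C) generate the vinylketeniminium ion, which undergoes the Ghosez-type intramolecular [2+2] at lower temperature to the cyclobutaniminium triflate F6. Aqueous NaHCO3 hydrolysis then gives 16.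

Step 15. The C4 alcohol is neopentylic and flanked by the C5 silyl ether, so acylation may be slow and forcing conditions may isomerise angelate to tiglate. The fallback sets out from 22 and comes back at 23. Esterification with 2-[bis(2,2,2-trifluoroethoxy)phosphoryl]propanoic acid (N,N'-dicyclohexylcarbodiimide, 4-(dimethylamino)pyridine) gives the phosphonopropanoate F7. Still–Gennari olefination (KN(SiMe3)2, 18-crown-6, THF, −78 °C, acetaldehyde) then builds the Z double bond on the substrate and gives 23.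

**Further compounds**
F1 | step 14 | tertiary cyclobutanol: compound 22 with OH in place of the C2 hydrogen (2,4-diol) | O[C@@H]1[C@@H](O[Si](CC)(CC)CC)C[C@@]2(C)[C@@H]3[C@@H](O[Si](C)(C)C(C)(C)C)CC(=C)[C@H]2[C@]3(O)C1(C)C
F2 | step 14 | hydroxy acetate: C4 acetate of F1 | CC(=O)O[C@@H]1[C@@H](O[Si](CC)(CC)CC)C[C@@]2(C)[C@@H]3[C@@H](O[Si](C)(C)C(C)(C)C)CC(=C)[C@H]2[C@]3(O)C1(C)C
F3 | step 14 | tertiary methyl oxalate: C2 methyl oxalate of F2 | CC(=O)O[C@@H]1[C@@H](O[Si](CC)(CC)CC)C[C@@]2(C)[C@@H]3[C@@H](O[Si](C)(C)C(C)(C)C)CC(=C)[C@H]2[C@]3(OC(=O)C(=O)OC)C1(C)C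
F4 | step 14 | deoxygenated acetate: C4 acetate of 22 | CC(=O)O[C@@H]1[C@@H](O[Si](CC)(CC)CC)C[C@@]2(C)[C@@H]3[C@@H](O[Si](C)(C)C(C)(C)C)CC(=C)[C@H]2[C@@H]3C1(C)C
F5 | step 9 | (2E,5S,6E,9S)-5-[(tert-butyldimethylsilyl)oxy]-9-[(4-methoxybenzyl)oxy]-N,N,3,7,11-pentamethyldodeca-2,6,10-trienamide | CN(C)C(=O)/C=C(\C)C[C@H](O[Si](C)(C)C(C)(C)C)/C=C(\C)C[C@H](OCc1ccc(OC)cc1)C=C(C)C
F6 | step 9 | cyclobutaniminium triflate: compound 16 with C6=N(+)Me2 in place of C6=O, trifluoromethanesulfonate salt | CC(C)=C[C@@H](OCc1ccc(OC)cc1)C[C@@]2(C)[C@@H]3[C@@H](O[Si](C)(C)C(C)(C)C)CC(=C)[C@H]2C3=[N+](C)C.[O-]S(=O)(=O)C(F)(F)F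
F7 | step 15 | phosphonopropanoate: C4 2-[bis(2,2,2-trifluoroethoxy)phosphoryl]propanoate of 22 (mixture at the phosphonate-bearing carbon) | CC(C(=O)O[C@@H]1[C@@H](O[Si](CC)(CC)CC)C[C@@]2(C)[C@@H]3[C@@H](O[Si](C)(C)C(C)(C)C)CC(=C)[C@H]2[C@@H]3C1(C)C)P(=O)(OCC(F)(F)F)OCC(F)(F)F
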